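**Retrosynthetic overview**

1. The target (45) comes from 43 by removal of one pivalate and nine benzyl ethers; 43 is cut in ring A (the central dihydrobenzofuran; locants O1, C2, C3, C3a, C4–C7, C7a) at O1–C7a and C3–C3a.
2. Key event: aryne 41 (C7a≡C3a, from silyl triflate 24, which already carries the complete oxolane on C4) inserts into the benzylic C3–O bond of the enantiopure trans-diaryloxirane 40 (which carries ring B, the outer dihydrobenzofuran); this three- to five-membered ring expansion joins the two halves and sets C3.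
3. Enabling feature: C3 of ring A is bonded to C5' of ring B, para to the ring-B oxygen O1' on C7a', so C3 can carry a para-quinone-methide-type cation, while C2 carries only a 4-oxyphenyl group that is switched off as its pivalate; O1 and C3 end on the adjacent arene carbons C7a and C3a (an aryne pair), and the bulky oxolane on C4 screens C3a so that oxygen adds at C7a.
4. 24 comes from oxolane 17: an Ir/isothiourea allylic alkylation (8 + 4) sets oxolane C3 and C4, the γ-lactone ring is closed in step 7, and two trans-selective Friedel–Crafts arylations set C5 and C2; the silyl-marked resorcinol ring is then unmasked, brominated and converted into the silyl triflate by retro-Brook rearrangement.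
5. 40 comes from Shi epoxidation of stilbene 39, made by Heck coupling of bromide 35 (ring B by Rh-carbene C–H insertion, then C2' epimerisation). Ring order: lactone/oxolane (steps 7–10), ring B (step 20), oxirane (step 24), ring A (step 25).

Key step: step 25

Assumption: the structure is taken exactly as written (ring B is attached through C5' and carries the 7'-hydroxyl); in steps 6 and 20 the antipode of each chiral catalyst is the one that delivers the configuration shown.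

Abbreviations: Bn = benzyl; TIPS = triisopropylsilyl; Ox = (2R,3S,4R,5S)-2,5-bis[4-(benzyloxy)phenyl]-4-[3,5-bis(benzyloxy)phenyl]oxolan-3-yl; RB = (2R,3R)-7-(benzyloxy)-2-[4-(benzyloxy)phenyl]-3-[3,5-bis(benzyloxy)phenyl]-2,3-dihydro-1-benzofuran-5-yl; L = O,O'-(1,1'-binaphthalene-2,2'-diyl) N,N-bis(1-phenylethyl)phosphoramidite; BTM = benzotetramisole.

**Route**

Step 1
Reactants: 1 3,5-bis(benzyloxy)benzaldehyde
Product: 2 ethyl (2E)-3-[3,5-bis(benzyloxy)phenyl]prop-2-enoate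
Conditions: (EtO)2P(O)CH2CO2Et, NaH, THF, 0 °C → rt
Reagents that add atoms: triethyl phosphonoacetate, CCOC(=O)CP(=O)(OCC)OCC
Why: Horner–Wadsworth–Emmons olefination with a stabilised phosphonate should give the (E)-cinnamate.

Step 2
Reactants: 2 ethyl (2E)-3-[3,5-bis(benzyloxy)phenyl]prop-2-enoate
Product: 3 (2E)-3-[3,5-bis(benzyloxy)phenyl]prop-2-en-1-ol
Conditions: i-Bu2AlH (2.2 equiv), CH2Cl2, −78 → 0 °C; aq. Rochelle salt
Reagents that add atoms: none
Why: 1,2-reduction of the conjugated ester by the aluminium hydride leaves the alkene and the benzyl ethers untouched.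

Step 3
Reactants: 3 (2E)-3-[3,5-bis(benzyloxy)phenyl]prop-2-en-1-ol
Product: 4 tert-butyl (2E)-3-[3,5-bis(benzyloxy)phenyl]prop-2-en-1-yl carbonate
Conditions: Boc2O, Bu4NHSO4 (cat.), 30% aq. NaOH, CH2Cl2, 0 °C → rt
Reagents that add atoms: di-tert-butyl dicarbonate, CC(C)(C)OC(=O)OC(=O)OC(C)(C)C
Why: O-acylation of the primary allylic alcohol under phase-transfer conditions gives the linear carbonate that serves as the allyl electrophile.

Step 4
Reactants: 5 (3,5-dihydroxyphenyl)acetic acid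
Product: 7 {3,5-bis[(triisopropylsilyl)oxy]phenyl}acetic acid, via triisopropylsilyl ester 6 (not isolated)
Conditions: i-Pr3SiCl (3.3 equiv), imidazole, DMF, rt; then AcOH/THF/H2O, rt
Reagents that add atoms: chlorotriisopropylsilane, CC(C)[Si](Cl)(C(C)C)C(C)C
Why: exhaustive silylation followed by selective hydrolysis of the labile silyl ester leaves the hindered aryl silyl ethers, which mark this ring as the only one that can later be unmasked beside benzyl ethers.

Step 5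
Reactants: 7 {3,5-bis[(triisopropylsilyl)oxy]phenyl}acetic acid
Product: 8 pentafluorophenyl {3,5-bis[(triisopropylsilyl)oxy]phenyl}acetate
Conditions: C6F5OH, DCC, DMAP (cat.), CH2Cl2, 0 °C → rt
Reagents that add atoms: pentafluorophenol, Oc1c(F)c(F)c(F)c(F)c1F
Why: carbodiimide (Steglich-type) esterification gives the activated aryl ester required for isothiourea catalysis.

Step 6
Reactants: 8 pentafluorophenyl {3,5-bis[(triisopropylsilyl)oxy]phenyl}acetate; 4 tert-butyl (2E)-3-[3,5-bis(benzyloxy)phenyl]prop-2-en-1-yl carbonate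
Product: 10 (2S,3R)-3-[3,5-bis(benzyloxy)phenyl]-2-{3,5-bis[(triisopropylsilyl)oxy]phenyl}pent-4-enoic acid, via pentafluorophenyl ester 9 (not isolated)
Conditions: [Ir(cod)Cl]2 (2 mol %), L (4 mol %, pre-activated with n-PrNH2), BTM (10 mol %), i-Pr2NEt, THF, 25 °C; then LiOH, THF/H2O, 0 °C; 1 M HCl work-up
Reagents that add atoms: lithium hydroxide, [Li+].[OH-]
Why: stereodivergent dual-catalytic asymmetric allylic alkylation, in which the cyclometalated Ir-phosphoramidite allyl complex is attacked at its aryl-bearing terminus and fixes C3 while the isothiourea-bound ammonium enolate fixes C2, so both new stereocentres are under independent catalyst control and the (2S,3R) isomer is chosen by the pairing of antipodes; phenoxide rebound gives 9, which is hydrolysed cold without touching C2.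

Step 7
Reactants: 10 (2S,3R)-3-[3,5-bis(benzyloxy)phenyl]-2-{3,5-bis[(triisopropylsilyl)oxy]phenyl}pent-4-enoic acid
Product: 12 (3S,4R)-5-acetoxy-4-[3,5-bis(benzyloxy)phenyl]-3-{3,5-bis[(triisopropylsilyl)oxy]phenyl}oxolan-2-one (both C5 epimers), via hydroxy lactone 11 (not isolated)
Conditions: O3, pyridine (3 equiv), CH2Cl2, −78 °C (indicator end point); then Ac2O, DMAP, −78 → 0 °C
Reagents that add atoms: ozone, [O-][O+]=O; acetic anhydride, CC(=O)OC(C)=O
Why: ozonolysis in the presence of pyridine gives the aldehyde directly, which closes with the neighbouring carboxyl group to the five-membered hydroxy lactone and is trapped as the acylal by acetylation, so the enolisable aldehyde is never handled; C5 is formed as a mixture that is erased in step 8.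

Step 8
Reactants: 12 (3S,4R)-5-acetoxy lactone; 13 benzyl phenyl ether
Product: 14 (3S,4R,5S)-5-[4-(benzyloxy)phenyl]-4-[3,5-bis(benzyloxy)phenyl]-3-{3,5-bis[(triisopropylsilyl)oxy]phenyl}oxolan-2-one
Conditions: 13 (5 equiv), Me3SiOTf (0.2 equiv), CH2Cl2, −40 → −10 °C; Et3N quench
Reagents that add atoms: none
Why: Friedel–Crafts arylation of the cyclic acyloxycarbenium ion by the para position of the aryl ether on the face opposite to the two cis aryl groups at C3 and C4 sets C5 trans to the C4 aryl (5S).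

Step 9
Reactants: 14 (3S,4R,5S)-triaryl oxolan-2-one
Product: 16 (3S,4R,5S)-5-[4-(benzyloxy)phenyl]-4-[3,5-bis(benzyloxy)phenyl]-3-{3,5-bis[(triisopropylsilyl)oxy]phenyl}oxolan-2-yl acetate (both C2 epimers), via aluminium lactolate 15 (not isolated)
Conditions: i-Bu2AlH (1.2 equiv), CH2Cl2, −78 °C; then pyridine, DMAP, Ac2O, −78 → −20 °C
Reagents that add atoms: acetic anhydride, CC(=O)OC(C)=O
Why: reductive acetylation, in which the hydride stops at the aluminium lactolate at low temperature and acetylation in the same flask gives the anomeric acetate without ring opening or enolisation at the aryl-bearing C3.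

Step 10
Reactants: 16 (3S,4R,5S)-oxolan-2-yl acetate; 13 benzyl phenyl ether
Product: 17 (2R,3S,4R,5S)-2,5-bis[4-(benzyloxy)phenyl]-4-[3,5-bis(benzyloxy)phenyl]-3-{3,5-bis[(triisopropylsilyl)oxy]phenyl}oxolane
Conditions: 13 (8 equiv), Me3SiOTf (0.2 equiv), CH2Cl2, −78 → −40 °C; Et3N quench
Reagents that add atoms: none
Why: second Friedel–Crafts arylation through the cyclic oxocarbenium ion, attacked anti to the adjacent C3 aryl (and to the C4 aryl on the same face), sets C2 (R) trans to C3 and cis to the C5 aryl.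

Step 11
Reactants: 17 bis(silyl ether) oxolane
Product: 18 5-Ox-benzene-1,3-diol
Conditions: Bu4NF (2.2 equiv), AcOH (2.2 equiv), THF, 0 °C
Reagents that add atoms: none
Why: buffered fluoride cleaves only the two aryl silyl ethers and frees the resorcinol on the oxolane C3 aryl alone.

Step 12
Reactants: 18 5-Ox-benzene-1,3-diol
Product: 19 4-bromo-5-Ox-benzene-1,3-diol
Conditions: NBS (1.0 equiv), THF, −78 °C
Reagents that add atoms: N-bromosuccinimide, O=C1CCC(=O)N1Br
Why: electrophilic aromatic bromination, in which the free resorcinol ring is far more reactive than the ether rings and reacts at the position next to the alkyl group (para to one hydroxyl, ortho to the other), the usual site in 5-alkylresorcinols; the two such positions are equivalent.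

Step 13
Reactants: 19 4-bromo-5-Ox-benzene-1,3-diol
Product: 23 5-hydroxy-3-Ox-2-(trimethylsilyl)phenyl trifluoromethanesulfonate, via bis(trimethylsilyl) ether 20 (not isolated), via lithium phenoxide 21 (not isolated), via silyl ether triflate 22 (not isolated)
Conditions: (Me3Si)2NH, THF, 65 °C, then evaporation; n-BuLi (1.05 equiv), THF, −78 → −40 °C; Tf2O (1.1 equiv), −78 °C; then aq. NaHCO3, rt
Reagents that add atoms: hexamethyldisilazane, C[Si](C)(C)N[Si](C)(C)C; trifluoromethanesulfonic anhydride, O=S(=O)(OS(=O)(=O)C(F)(F)F)C(F)(F)F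
Why: O-silylation, bromine–lithium exchange and retro-Brook (1,3 O→C) silyl migration give the ortho-silyl lithium phenoxide, which is triflated; only the oxygen ortho to bromine can deliver silicon, so the two oxygens are differentiated, and the remaining aryl O–silyl group is hydrolysed on work-up.

Step 14
Reactants: 23 5-hydroxy-3-Ox-2-(trimethylsilyl)phenyl trifluoromethanesulfonate
Product: 24 5-(benzyloxy)-3-Ox-2-(trimethylsilyl)phenyl trifluoromethanesulfonate
Conditions: BnOH, PPh3, DIAD, THF, 0 °C → rt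
Reagents that add atoms: benzyl alcohol, OCc1ccccc1
Why: Mitsunobu O-alkylation benzylates the phenol under neutral conditions that do not trigger the silyl triflate.

Step 15
Reactants: 25 2-(benzyloxy)phenol
Product: 26 2-(benzyloxy)-4,6-dibromophenol
Conditions: NBS (2.05 equiv), MeCN, 0 °C → rt
Reagents that add atoms: N-bromosuccinimide, O=C1CCC(=O)N1Br
Why: electrophilic bromination ortho and para to the free hydroxyl, the stronger director, gives the 4,6-dibromide.

Step 16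
Reactants: 26 2-(benzyloxy)-4,6-dibromophenol; 27 1-(benzyloxy)-4-(chloromethyl)benzene
Product: 28 1-(benzyloxy)-2-{[4-(benzyloxy)phenyl]methoxy}-3,5-dibromobenzene
Conditions: K2CO3, NaI (cat.), DMF, 60 °C
Reagents that add atoms: none
Why: Williamson ether synthesis installs the benzylic O–CH2 group whose C–H bond is used in step 20.

Step 17
Reactants: 28 1-(benzyloxy)-2-{[4-(benzyloxy)phenyl]methoxy}-3,5-dibromobenzene; 1 3,5-bis(benzyloxy)benzaldehyde
Product: 30 [3-(benzyloxy)-2-{[4-(benzyloxy)phenyl]methoxy}-5-bromophenyl][3,5-bis(benzyloxy)phenyl]methanol (racemic), via arylmagnesium chloride 29 (not isolated)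
Conditions: i-PrMgCl·LiCl (1.05 equiv), THF, −20 °C; then 1, −20 → 0 °C; aq. NH4Cl
Reagents that add atoms: none
Why: bromine–magnesium exchange is selective for the bromine ortho to the alkoxy group (inductive and chelation acceleration) and the aryl Grignard reagent adds to the aldehyde; the carbinol centre is removed in the next step.

Step 18
Reactants: 30 diaryl carbinol
Product: 31 [3-(benzyloxy)-2-{[4-(benzyloxy)phenyl]methoxy}-5-bromophenyl][3,5-bis(benzyloxy)phenyl]methanone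
Conditions: n-Pr4NRuO4 (5 mol %), N-methylmorpholine N-oxide (1.5 equiv), 4 Å MS, CH2Cl2, rt
Reagents that add atoms: none
Why: catalytic perruthenate oxidation converts the diaryl carbinol into the ketone without touching the benzyl ethers or the aryl bromide.

Step 19
Reactants: 31 diaryl ketone
Product: 32 hydrazone of 31 (E/Z mixture)
Conditions: N2H4·H2O (10 equiv), AcOH (cat.), EtOH, 80 °C
Reagents that add atoms: hydrazine, NN
Why: condensation with excess hydrazine gives the N-unsubstituted hydrazone, the precursor of the diaryldiazomethane.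

Step 20
Reactants: 32 hydrazone
Product: 34 (2S,3R)-7-(benzyloxy)-2-[4-(benzyloxy)phenyl]-3-[3,5-bis(benzyloxy)phenyl]-5-bromo-2,3-dihydro-1-benzofuran (cis), via diaryldiazomethane 33 (not isolated)
Conditions: MnO2, CH2Cl2, 0 °C, filtration through Celite; filtrate added slowly to Rh2(R-PTAD)4 (1 mol %), CH2Cl2, 0 °C
Reagents that add atoms: none
Why: oxidation to the diazo compound and Rh-catalysed intramolecular C–H insertion of the donor/donor carbene into the benzylic O–CH2 bond (five-membered ring) form ring B; the chiral carboxylate ligands set C3' (R) and the concerted insertion gives the cis isomer.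

Step 21
Reactants: 34 cis-(2S,3R)-dihydrobenzofuran
Product: 35 (2R,3R)-7-(benzyloxy)-2-[4-(benzyloxy)phenyl]-3-[3,5-bis(benzyloxy)phenyl]-5-bromo-2,3-dihydro-1-benzofuran (trans)
Conditions: CF3CO2H (2 equiv), CH2Cl2 (dilute), 0 °C → rt
Reagents that add atoms: none
Why: acid-mediated epimerisation at C2' through reversible C2'–O heterolysis to the 4-benzyloxybenzyl cation (C3' is not touched) should give the thermodynamically preferred trans isomer.

Step 22
Reactants: 36 4-ethenylphenyl acetate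
Product: 38 4-ethenylphenyl 2,2-dimethylpropanoate, via sodium 4-ethenylphenolate 37 (not isolated)
Conditions: NaOMe (1.0 equiv), MeOH, 0 °C, then evaporation; t-BuCOCl (1.1 equiv), THF, 0 °C → rt
Reagents that add atoms: pivaloyl chloride, CC(C)(C)C(Cl)=O
Why: methanolysis of the acetate and O-acylation of the phenoxide give the pivalate, chosen because it is electron-poor and should survive carbonate buffer and fluoride.

Step 23
Reactants: 35 trans-(2R,3R)-5-bromo-dihydrobenzofuran; 38 4-ethenylphenyl 2,2-dimethylpropanoate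
Product: 39 4-[(E)-2-RB-ethenyl]phenyl 2,2-dimethylpropanoate
Conditions: Pd2(dba)3 (2 mol %), P(t-Bu)3·HBF4 (5 mol %), Cy2NMe (1.5 equiv), dioxane, 70 °C
Reagents that add atoms: none
Why: the Heck reaction of the aryl bromide with the styrene gives the (E)-stilbene.

Step 24
Reactants: 39 (E)-stilbene
Product: 40 4-[(2R,3R)-3-RB-oxiran-2-yl]phenyl 2,2-dimethylpropanoate
Conditions: 1,2:4,5-di-O-isopropylidene-D-erythro-2,3-hexodiulo-2,6-pyranose (0.3 equiv), KHSO5 (as Oxone), K2CO3, Bu4NHSO4 (cat.), Na2B4O7 buffer, MeCN/dimethoxymethane/H2O, 0 °C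
Reagents that add atoms: potassium peroxymonosulfate, [K+].[O-]S(=O)(=O)OO
Why: Shi epoxidation, in which the fructose-derived dioxirane epoxidises the trans-disubstituted alkene through the spiro transition state under reagent control, should give the (2R,3R)-oxirane irrespective of the remote stereocentres; the basic buffer protects the acid-labile product.

Step 25
Reactants: 24 5-(benzyloxy)-3-Ox-2-(trimethylsilyl)phenyl trifluoromethanesulfonate; 40 4-[(2R,3R)-3-RB-oxiran-2-yl]phenyl 2,2-dimethylpropanoate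
Product: 43 4-[(2S,3S)-6-(benzyloxy)-4-Ox-3-RB-2,3-dihydro-1-benzofuran-2-yl]phenyl 2,2-dimethylpropanoate, via aryne 41 (not isolated), via oxiranium betaine 42 (not isolated)
Conditions: CsF (3 equiv), 40 (2 equiv, excess recovered), MeCN/toluene 1:1, 4 Å MS, 25 → 45 °C
Reagents that add atoms: none
Why: Proposed new method: fluoride-induced 1,2-elimination of 24 gives aryne 41, whose carbon remote from the oxolane (the future C7a) is attacked by the oxirane oxygen of 40 to give the ortho-oxiranium aryl anion 42; heterolysis of the oxiranium C3–O bond and collapse of the aryl anion onto C3 then insert the two aryne carbons into that bond. The closest known reaction type is the formal insertion of benzyne into the benzylic C–O bond of styrene oxide to give a 3-aryl-2,3-dihydrobenzofuran, which has not been shown for 2,3-diaryloxiranes, for transfer of configuration or for an aryne of this size. Ring A closes by ring expansion of the oxirane (three to five atoms): O1–C7a forms in the intermolecular addition and C3–C3a in a 5-exo-trig collapse of the aryl carbanion onto the cation, whose quinoid C=C is exocyclic. C2 is not touched (its C–O bond persists), so (2R) in 40 becomes (2S) in 43 only by a change of priorities; C3 is set in the ring closure, where ion-pair collapse on the face from which oxygen departs and the preference of the two aryl groups for a trans arrangement both lead to (3S). Three selectivities are needed: oxygen attack at the aryne carbon remote from C4, secured by the bulk of the tetrasubstituted oxolane next to C3a against only a weak opposing inductive effect of the benzyloxy group; cleavage of C3–O and not C2–O, secured by the para ring oxygen O1' of ring B on the C3 aryl against the electron-poor 4-pivaloyloxyphenyl group on C2; and C–C bond formation in preference to proton transfer, the only proton within reach of the aryl anion being an oxirane C–H.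

Step 26
Reactants: 43 pivalate nonabenzyl ether
Product: 44 4-[(2S,3S)-6-(benzyloxy)-4-Ox-3-RB-2,3-dihydro-1-benzofuran-2-yl]phenol
Conditions: K2CO3 (0.5 equiv), MeOH/THF 1:1, 40 °C
Reagents that add atoms: none
Why: base-catalysed transesterification removes the single aryl pivalate under conditions that leave all benzylic ethers and stereocentres alone.

Step 27
Reactants: 44 phenol nonabenzyl ether
Product: 45 target
Conditions: H2 (1 atm), Pd(OH)2/C, THF/MeOH, rt
Reagents that add atoms: none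
Why: hydrogenolysis of the nine benzyl ethers under neutral conditions avoids the acid to which the oxolane benzylic ethers are sensitive; the reaction is stopped at full debenzylation to spare the ring C–O bonds.

**Compound list**

1 | 3,5-bis(benzyloxy)benzaldehyde | O=Cc1cc(OCc2ccccc2)cc(OCc2ccccc2)c1 | starting material
2 | ethyl (2E)-3-[3,5-bis(benzyloxy)phenyl]prop-2-enoate | CCOC(=O)/C=C/c1cc(OCc2ccccc2)cc(OCc2ccccc2)c1 | intermediate
3 | (2E)-3-[3,5-bis(benzyloxy)phenyl]prop-2-en-1-ol | OC/C=C/c1cc(OCc2ccccc2)cc(OCc2ccccc2)c1 | intermediate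
4 | tert-butyl (2E)-3-[3,5-bis(benzyloxy)phenyl]prop-2-en-1-yl carbonate | CC(C)(C)OC(=O)OC/C=C/c1cc(OCc2ccccc2)cc(OCc2ccccc2)c1 | intermediate
5 | (3,5-dihydroxyphenyl)acetic acid | OC(=O)Cc1cc(O)cc(O)c1 | starting material
6 | triisopropylsilyl {3,5-bis[(triisopropylsilyl)oxy]phenyl}acetate | CC(C)[Si](C(C)C)(C(C)C)OC(=O)Cc1cc(O[Si](C(C)C)(C(C)C)C(C)C)cc(O[Si](C(C)C)(C(C)C)C(C)C)c1 | intermediate
7 | {3,5-bis[(triisopropylsilyl)oxy]phenyl}acetic acid | OC(=O)Cc1cc(O[Si](C(C)C)(C(C)C)C(C)C)cc(O[Si](C(C)C)(C(C)C)C(C)C)c1 | intermediate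
8 | pentafluorophenyl {3,5-bis[(triisopropylsilyl)oxy]phenyl}acetate | O=C(Cc1cc(O[Si](C(C)C)(C(C)C)C(C)C)cc(O[Si](C(C)C)(C(C)C)C(C)C)c1)Oc1c(F)c(F)c(F)c(F)c1F | intermediate
9 | pentafluorophenyl (2S,3R)-3-[3,5-bis(benzyloxy)phenyl]-2-{3,5-bis[(triisopropylsilyl)oxy]phenyl}pent-4-enoate | CC(C)[Si](C(C)C)(C(C)C)Oc3cc(O[Si](C(C)C)(C(C)C)C(C)C)cc([C@@H](C(=O)Oc4c(F)c(F)c(F)c(F)c4F)[C@H](c5cc(OCc6ccccc6)cc(OCc6ccccc6)c5)C=C)c3 | intermediate
10 | (2S,3R)-3-[3,5-bis(benzyloxy)phenyl]-2-{3,5-bis[(triisopropylsilyl)oxy]phenyl}pent-4-enoic acid | CC(C)[Si](C(C)C)(C(C)C)Oc3cc(O[Si](C(C)C)(C(C)C)C(C)C)cc([C@@H](C(O)=O)[C@H](c5cc(OCc6ccccc6)cc(OCc6ccccc6)c5)C=C)c3 | intermediate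
11 | (3S,4R)-4-[3,5-bis(benzyloxy)phenyl]-3-{3,5-bis[(triisopropylsilyl)oxy]phenyl}-5-hydroxyoxolan-2-one (both C5 epimers) | CC(C)[Si](C(C)C)(C(C)C)Oc3cc(O[Si](C(C)C)(C(C)C)C(C)C)cc([C@@H]4[C@H](c5cc(OCc6ccccc6)cc(OCc6ccccc6)c5)C(O)OC4=O)c3 | intermediate
12 | (3S,4R)-5-acetoxy-4-[3,5-bis(benzyloxy)phenyl]-3-{3,5-bis[(triisopropylsilyl)oxy]phenyl}oxolan-2-one (both C5 epimers) | CC(C)[Si](C(C)C)(C(C)C)Oc3cc(O[Si](C(C)C)(C(C)C)C(C)C)cc([C@@H]4[C@H](c5cc(OCc6ccccc6)cc(OCc6ccccc6)c5)C(OC(C)=O)OC4=O)c3 | intermediate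
13 | benzyl phenyl ether | c1ccc(OCc2ccccc2)cc1 | starting material
14 | (3S,4R,5S)-5-[4-(benzyloxy)phenyl]-4-[3,5-bis(benzyloxy)phenyl]-3-{3,5-bis[(triisopropylsilyl)oxy]phenyl}oxolan-2-one | CC(C)[Si](C(C)C)(C(C)C)Oc3cc(O[Si](C(C)C)(C(C)C)C(C)C)cc([C@@H]4[C@H](c5cc(OCc6ccccc6)cc(OCc6ccccc6)c5)[C@@H](c5ccc(OCc6ccccc6)cc5)OC4=O)c3 | intermediate
15 | diisobutylaluminium (3S,4R,5S)-5-[4-(benzyloxy)phenyl]-4-[3,5-bis(benzyloxy)phenyl]-3-{3,5-bis[(triisopropylsilyl)oxy]phenyl}oxolan-2-olate (both C2 epimers) | CC(C)[Si](C(C)C)(C(C)C)Oc3cc(O[Si](C(C)C)(C(C)C)C(C)C)cc([C@@H]4[C@H](c5cc(OCc6ccccc6)cc(OCc6ccccc6)c5)[C@@H](c5ccc(OCc6ccccc6)cc5)OC4O[Al](CC(C)C)CC(C)C)c3 | intermediate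
16 | (3S,4R,5S)-5-[4-(benzyloxy)phenyl]-4-[3,5-bis(benzyloxy)phenyl]-3-{3,5-bis[(triisopropylsilyl)oxy]phenyl}oxolan-2-yl acetate (both C2 epimers) | CC(C)[Si](C(C)C)(C(C)C)Oc3cc(O[Si](C(C)C)(C(C)C)C(C)C)cc([C@@H]4[C@H](c5cc(OCc6ccccc6)cc(OCc6ccccc6)c5)[C@@H](c5ccc(OCc6ccccc6)cc5)OC4OC(C)=O)c3 | intermediate
17 | (2R,3S,4R,5S)-2,5-bis[4-(benzyloxy)phenyl]-4-[3,5-bis(benzyloxy)phenyl]-3-{3,5-bis[(triisopropylsilyl)oxy]phenyl}oxolane | CC(C)[Si](C(C)C)(C(C)C)Oc3cc(O[Si](C(C)C)(C(C)C)C(C)C)cc([C@@H]4[C@H](c5cc(OCc6ccccc6)cc(OCc6ccccc6)c5)[C@@H](c5ccc(OCc6ccccc6)cc5)O[C@H]4c4ccc(OCc6ccccc6)cc4)c3 | intermediate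
18 | 5-{(2R,3S,4R,5S)-2,5-bis[4-(benzyloxy)phenyl]-4-[3,5-bis(benzyloxy)phenyl]oxolan-3-yl}benzene-1,3-diol | Oc3cc(O)cc([C@@H]4[C@H](c5cc(OCc6ccccc6)cc(OCc6ccccc6)c5)[C@@H](c5ccc(OCc6ccccc6)cc5)O[C@H]4c4ccc(OCc6ccccc6)cc4)c3 | intermediate
19 | 4-bromo-5-Ox-benzene-1,3-diol | Oc3cc(O)cc([C@@H]4[C@H](c5cc(OCc6ccccc6)cc(OCc6ccccc6)c5)[C@@H](c5ccc(OCc6ccccc6)cc5)O[C@H]4c4ccc(OCc6ccccc6)cc4)c3Br | intermediate
20 | 2-bromo-3-Ox-1,5-bis[(trimethylsilyl)oxy]benzene | C[Si](C)(C)Oc3cc(O[Si](C)(C)C)cc([C@@H]4[C@H](c5cc(OCc6ccccc6)cc(OCc6ccccc6)c5)[C@@H](c5ccc(OCc6ccccc6)cc5)O[C@H]4c4ccc(OCc6ccccc6)cc4)c3Br | intermediate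
21 | lithium 3-Ox-2-(trimethylsilyl)-5-[(trimethylsilyl)oxy]phenolate | [Li+].[O-]c3cc(O[Si](C)(C)C)cc([C@@H]4[C@H](c5cc(OCc6ccccc6)cc(OCc6ccccc6)c5)[C@@H](c5ccc(OCc6ccccc6)cc5)O[C@H]4c4ccc(OCc6ccccc6)cc4)c3[Si](C)(C)C | intermediate
22 | 3-Ox-2-(trimethylsilyl)-5-[(trimethylsilyl)oxy]phenyl trifluoromethanesulfonate | FC(F)(F)S(=O)(=O)Oc3cc(O[Si](C)(C)C)cc([C@@H]4[C@H](c5cc(OCc6ccccc6)cc(OCc6ccccc6)c5)[C@@H](c5ccc(OCc6ccccc6)cc5)O[C@H]4c4ccc(OCc6ccccc6)cc4)c3[Si](C)(C)C | intermediate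
23 | 5-hydroxy-3-Ox-2-(trimethylsilyl)phenyl trifluoromethanesulfonate | FC(F)(F)S(=O)(=O)Oc3cc(O)cc([C@@H]4[C@H](c5cc(OCc6ccccc6)cc(OCc6ccccc6)c5)[C@@H](c5ccc(OCc6ccccc6)cc5)O[C@H]4c4ccc(OCc6ccccc6)cc4)c3[Si](C)(C)C | intermediate
24 | 5-(benzyloxy)-3-Ox-2-(trimethylsilyl)phenyl trifluoromethanesulfonate | FC(F)(F)S(=O)(=O)Oc3cc(OCc6ccccc6)cc([C@@H]4[C@H](c5cc(OCc6ccccc6)cc(OCc6ccccc6)c5)[C@@H](c5ccc(OCc6ccccc6)cc5)O[C@H]4c4ccc(OCc6ccccc6)cc4)c3[Si](C)(C)C | intermediate
25 | 2-(benzyloxy)phenol | Oc1ccccc1OCc1ccccc1 | starting material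
26 | 2-(benzyloxy)-4,6-dibromophenol | Oc1c(Br)cc(Br)cc1OCc1ccccc1 | intermediate
27 | 1-(benzyloxy)-4-(chloromethyl)benzene | ClCc1ccc(OCc2ccccc2)cc1 | starting material
28 | 1-(benzyloxy)-2-{[4-(benzyloxy)phenyl]methoxy}-3,5-dibromobenzene | Brc1cc(Br)cc(OCc2ccccc2)c1OCc1ccc(OCc2ccccc2)cc1 | intermediate
29 | [3-(benzyloxy)-2-{[4-(benzyloxy)phenyl]methoxy}-5-bromophenyl]magnesium chloride | Cl[Mg]c1cc(Br)cc(OCc2ccccc2)c1OCc1ccc(OCc2ccccc2)cc1 | intermediate
30 | [3-(benzyloxy)-2-{[4-(benzyloxy)phenyl]methoxy}-5-bromophenyl][3,5-bis(benzyloxy)phenyl]methanol (racemic) | OC(c1cc(OCc2ccccc2)cc(OCc2ccccc2)c1)c1cc(Br)cc(OCc2ccccc2)c1OCc1ccc(OCc2ccccc2)cc1 | intermediate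
31 | [3-(benzyloxy)-2-{[4-(benzyloxy)phenyl]methoxy}-5-bromophenyl][3,5-bis(benzyloxy)phenyl]methanone | O=C(c1cc(OCc2ccccc2)cc(OCc2ccccc2)c1)c1cc(Br)cc(OCc2ccccc2)c1OCc1ccc(OCc2ccccc2)cc1 | intermediate
32 | hydrazone of 31 (E/Z mixture) | NN=C(c1cc(OCc2ccccc2)cc(OCc2ccccc2)c1)c1cc(Br)cc(OCc2ccccc2)c1OCc1ccc(OCc2ccccc2)cc1 | intermediate
33 | 1-(benzyloxy)-2-{[4-(benzyloxy)phenyl]methoxy}-3-{[3,5-bis(benzyloxy)phenyl](diazo)methyl}-5-bromobenzene | [N-]=[N+]=C(c1cc(OCc2ccccc2)cc(OCc2ccccc2)c1)c1cc(Br)cc(OCc2ccccc2)c1OCc1ccc(OCc2ccccc2)cc1 | intermediate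
34 | (2S,3R)-7-(benzyloxy)-2-[4-(benzyloxy)phenyl]-3-[3,5-bis(benzyloxy)phenyl]-5-bromo-2,3-dihydro-1-benzofuran (cis) | Brc1cc(OCc6ccccc6)c2c(c1)[C@@H](c1cc(OCc6ccccc6)cc(OCc6ccccc6)c1)[C@@H](c1ccc(OCc6ccccc6)cc1)O2 | intermediate
35 | (2R,3R)-7-(benzyloxy)-2-[4-(benzyloxy)phenyl]-3-[3,5-bis(benzyloxy)phenyl]-5-bromo-2,3-dihydro-1-benzofuran (trans) | Brc1cc(OCc6ccccc6)c2c(c1)[C@@H](c1cc(OCc6ccccc6)cc(OCc6ccccc6)c1)[C@H](c1ccc(OCc6ccccc6)cc1)O2 | intermediate
36 | 4-ethenylphenyl acetate | CC(=O)Oc1ccc(C=C)cc1 | starting material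
37 | sodium 4-ethenylphenolate | [Na+].[O-]c1ccc(C=C)cc1 | intermediate
38 | 4-ethenylphenyl 2,2-dimethylpropanoate | CC(C)(C)C(=O)Oc1ccc(C=C)cc1 | intermediate
39 | 4-[(E)-2-RB-ethenyl]phenyl 2,2-dimethylpropanoate | CC(C)(C)C(=O)Oc1ccc(/C=C/c2cc(OCc6ccccc6)c3c(c2)[C@@H](c2cc(OCc6ccccc6)cc(OCc6ccccc6)c2)[C@H](c2ccc(OCc6ccccc6)cc2)O3)cc1 | intermediate
40 | 4-[(2R,3R)-3-RB-oxiran-2-yl]phenyl 2,2-dimethylpropanoate | CC(C)(C)C(=O)Oc1ccc([C@H]7O[C@@H]7c2cc(OCc6ccccc6)c3c(c2)[C@@H](c2cc(OCc6ccccc6)cc(OCc6ccccc6)c2)[C@H](c2ccc(OCc6ccccc6)cc2)O3)cc1 | intermediate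
41 | 5-(benzyloxy)-3-Ox-1,2-didehydrobenzene (aryne) | C1#CC([C@@H]4[C@H](c5cc(OCc6ccccc6)cc(OCc6ccccc6)c5)[C@@H](c5ccc(OCc6ccccc6)cc5)O[C@H]4c4ccc(OCc6ccccc6)cc4)=CC(OCc6ccccc6)=C1 | intermediate
42 | (2R,3R)-1-[5-(benzyloxy)-3-Ox-phenyl-2-ide]-2-[4-(pivaloyloxy)phenyl]-3-RB-oxiranium (betaine) | CC(C)(C)C(=O)Oc1ccc([C@H]7[O+](c8cc(OCc6ccccc6)cc([C@@H]4[C@H](c5cc(OCc6ccccc6)cc(OCc6ccccc6)c5)[C@@H](c5ccc(OCc6ccccc6)cc5)O[C@H]4c4ccc(OCc6ccccc6)cc4)[c-]8)[C@@H]7c2cc(OCc6ccccc6)c3c(c2)[C@@H](c2cc(OCc6ccccc6)cc(OCc6ccccc6)c2)[C@H](c2ccc(OCc6ccccc6)cc2)O3)cc1 | intermediate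
43 | 4-[(2S,3S)-6-(benzyloxy)-4-Ox-3-RB-2,3-dihydro-1-benzofuran-2-yl]phenyl 2,2-dimethylpropanoate | CC(C)(C)C(=O)Oc1ccc([C@H]2Oc3cc(OCc6ccccc6)cc([C@@H]4[C@H](c5cc(OCc6ccccc6)cc(OCc6ccccc6)c5)[C@@H](c5ccc(OCc6ccccc6)cc5)O[C@H]4c4ccc(OCc6ccccc6)cc4)c3[C@@H]2c2cc(OCc6ccccc6)c3c(c2)[C@@H](c2cc(OCc6ccccc6)cc(OCc6ccccc6)c2)[C@H](c2ccc(OCc6ccccc6)cc2)O3)cc1 | intermediate
44 | 4-[(2S,3S)-6-(benzyloxy)-4-Ox-3-RB-2,3-dihydro-1-benzofuran-2-yl]phenol | Oc1ccc([C@H]2Oc3cc(OCc6ccccc6)cc([C@@H]4[C@H](c5cc(OCc6ccccc6)cc(OCc6ccccc6)c5)[C@@H](c5ccc(OCc6ccccc6)cc5)O[C@H]4c4ccc(OCc6ccccc6)cc4)c3[C@@H]2c2cc(OCc6ccccc6)c3c(c2)[C@@H](c2cc(OCc6ccccc6)cc(OCc6ccccc6)c2)[C@H](c2ccc(OCc6ccccc6)cc2)O3)cc1 | intermediate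
45 | 5-[(2S,3R,4S,5R)-4-{(2S,3S)-3-[(2R,3R)-3-(3,5-dihydroxyphenyl)-7-hydroxy-2-(4-hydroxyphenyl)-2,3-dihydro-1-benzofuran-5-yl]-6-hydroxy-2-(4-hydroxyphenyl)-2,3-dihydro-1-benzofuran-4-yl}-2,5-bis(4-hydroxyphenyl)oxolan-3-yl]benzene-1,3-diol | Oc1ccc([C@H]2Oc3cc(O)cc([C@@H]4[C@H](c5cc(O)cc(O)c5)[C@@H](c5ccc(O)cc5)O[C@H]4c4ccc(O)cc4)c3[C@@H]2c2cc(O)c3c(c2)[C@@H](c2cc(O)cc(O)c2)[C@H](c2ccc(O)cc2)O3)cc1 | target

**Step count and risks**

Total step count: 27. Longest linear sequence: 15 steps (1–3, 6–14, 25–27).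

Steps most likely to fail:

Step 25 (proposed new method). The oxirane oxygen may add to both aryne carbons, or proton transfer within the betaine may outrun C–C bond formation. The fallback builds ring A with the phenol oxygen instead, using known reaction types, and sets out from 18 and 39. Stilbene 39 is epoxidised with the enantiomeric (L-fructose-derived) Shi ketone to the (2S,3S)-oxirane F1. Resorcinol 18 and the (2S,3S)-oxirane F1 in (CF3)2CHOH at 0 °C should undergo a stereospecific Friedel–Crafts opening of the oxirane at its benzylic C3 with inversion (attack by the resorcinol carbon next to the oxolane; the two such positions are equivalent), giving the hydroxy diphenol F2. Mitsunobu cyclodehydration of F2 (PPh3, DIAD, THF) lets the ortho phenol displace the secondary hydroxyl with inversion and gives the 6-hydroxy ring-A compound F3. O-Benzylation of F3 (BnBr, K2CO3, acetone) returns to 43.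

Step 10. The oxocarbenium ion may lose the proton at the aryl-bearing C3 (epimerisation through the enol ether), or the acid may ionise the C5 benzylic ether. The fallback replaces the Friedel–Crafts arylation by an arylzinc substitution and sets out from 14. Reduction with i-Bu2AlH at −78 °C gives the lactol F4; PhSO2H and CaCl2 in CH2Cl2 convert it into the anomeric sulfone F5; treatment of F5 with the arylzinc reagent from 4-BnOC6H4MgBr and ZnBr2 in THF at 0 °C should deliver the aryl group trans to the C3 aryl and return to 17.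

Step 6. The activated ester may enolise after the coupling, or a mismatched catalyst pairing may erode the diastereoselectivity. The fallback is an enantioselective Ireland–Claisen rearrangement and sets out from 7 and 3. DCC/DMAP esterification gives the cinnamyl ester F6; enolisation of F6 as the chiral boron enolate (one antipode of 2-bromo-4,5-diphenyl-1,3-bis(4-tolylsulfonyl)-1,3,2-diazaborolidine, tertiary amine, CH2Cl2 or toluene/hexane chosen for the enolate geometry that leads to the 2,3-anti acid) and [3,3]-rearrangement at −78 °C → rt return directly to 10.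

**Further compounds**

F1 | step 25 | 4-[(2S,3S)-3-RB-oxiran-2-yl]phenyl 2,2-dimethylpropanoate | CC(C)(C)C(=O)Oc1ccc([C@@H]7O[C@H]7c2cc(OCc6ccccc6)c3c(c2)[C@@H](c2cc(OCc6ccccc6)cc(OCc6ccccc6)c2)[C@H](c2ccc(OCc6ccccc6)cc2)O3)cc1
F2 | step 25 | 4-[(1R,2S)-2-(2,4-dihydroxy-6-Ox-phenyl)-1-hydroxy-2-RB-ethyl]phenyl 2,2-dimethylpropanoate | CC(C)(C)C(=O)Oc1ccc([C@H](O)[C@@H](c2cc(OCc6ccccc6)c3c(c2)[C@@H](c2cc(OCc6ccccc6)cc(OCc6ccccc6)c2)[C@H](c2ccc(OCc6ccccc6)cc2)O3)c2c(O)cc(O)cc2[C@@H]4[C@H](c5cc(OCc6ccccc6)cc(OCc6ccccc6)c5)[C@@H](c5ccc(OCc6ccccc6)cc5)O[C@H]4c4ccc(OCc6ccccc6)cc4)cc1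
F3 | step 25 | 4-[(2S,3S)-6-hydroxy-4-Ox-3-RB-2,3-dihydro-1-benzofuran-2-yl]phenyl 2,2-dimethylpropanoate | CC(C)(C)C(=O)Oc1ccc([C@H]2Oc3cc(O)cc([C@@H]4[C@H](c5cc(OCc6ccccc6)cc(OCc6ccccc6)c5)[C@@H](c5ccc(OCc6ccccc6)cc5)O[C@H]4c4ccc(OCc6ccccc6)cc4)c3[C@@H]2c2cc(OCc6ccccc6)c3c(c2)[C@@H](c2cc(OCc6ccccc6)cc(OCc6ccccc6)c2)[C@H](c2ccc(OCc6ccccc6)cc2)O3)cc1
F4 | step 10 | (3S,4R,5S)-5-[4-(benzyloxy)phenyl]-4-[3,5-bis(benzyloxy)phenyl]-3-{3,5-bis[(triisopropylsilyl)oxy]phenyl}oxolan-2-ol (both C2 epimers) | CC(C)[Si](C(C)C)(C(C)C)Oc3cc(O[Si](C(C)C)(C(C)C)C(C)C)cc([C@@H]4[C@H](c5cc(OCc6ccccc6)cc(OCc6ccccc6)c5)[C@@H](c5ccc(OCc6ccccc6)cc5)OC4O)c3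
F5 | step 10 | (3S,4R,5S)-2-(benzenesulfonyl)-5-[4-(benzyloxy)phenyl]-4-[3,5-bis(benzyloxy)phenyl]-3-{3,5-bis[(triisopropylsilyl)oxy]phenyl}oxolane (both C2 epimers) | CC(C)[Si](C(C)C)(C(C)C)Oc3cc(O[Si](C(C)C)(C(C)C)C(C)C)cc([C@@H]4[C@H](c5cc(OCc6ccccc6)cc(OCc6ccccc6)c5)[C@@H](c5ccc(OCc6ccccc6)cc5)OC4S(=O)(=O)c7ccccc7)c3
F6 | step 6 | (2E)-3-[3,5-bis(benzyloxy)phenyl]prop-2-en-1-yl {3,5-bis[(triisopropylsilyl)oxy]phenyl}acetate | CC(C)[Si](C(C)C)(C(C)C)Oc1cc(CC(=O)OC/C=C/c2cc(OCc3ccccc3)cc(OCc3ccccc3)c2)cc(O[Si](C(C)C)(C(C)C)C(C)C)c1
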